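I decide to keep the books on the starting material and not on the second substrate, though the second substrate is the reagent charged in the smaller amount in east, south, south-west and west.

| flask | starting material | second substrate | free catalyst | temperature | remark | time |
|---|---|---|---|---|---|---|
| red | 1.5 M | 1 M | 3 mM | 5 °C | run made earlier |  |
| amber | 1.5 M | 1.7 M | 3 mM | 25 °C | run made earlier |  |
| east | 1.5 M | 0.750 M | 3.0 mM | 40 °C |  | 15 h |
| south | 1.5 M | 0.750 M | 3.0 mM | 25 °C |  | 15 h |
| south-west | 1.5 M | 0.750 M | 3.0 mM | 10 °C |  | 15 h |
| west | 1.5 M | 0.750 M | 3.0 mM |  | at 40 °C until 5.0 h, from then on at 10 °C | 15 h |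

- red (time / h: target / %, starting material / %): 3.00: 4.7, 99.0; 8.00: 7.1, 92.8; 15.0: 12.8, 86.5; 25.0: 21.7, 77.3; 30.0: 24.6, 75.1; 50.0: 42.2, 61.7; 60.0: 43.6, 55.5
- amber (time / h: target / %, starting material / %): 1.33: 8.9, 90.2; 2.00: 15.3, 86.4; 3.00: 19.1, 79.9; 5.00: 32.2, 68.9; 8.00: 44.0, 55.6; 12.0: 53.3, 45.3; 20.0: 65.3, 36.6

(standard deviation of a reading: 1 percentage point)

- a reading or a percentage of target counts all its forms, free or not

- which flask leads in amount of target, in percent of the starting material charged ("all alike" within 1.5 percentage points) (east / south / south-west / west / all alike)
- how much target is there at the end, in percent of the starting material charged: east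
- how much target is there at the end, in percent of the starting material charged: south
- how much target is there at the end, in percent of the starting material charged: south-west
- how much target is there at the end, in percent of the starting material charged: west

If each target took one second substrate, that reagent would be the limiting reagent and the books would close at 50.0% of the starting material. The red run tests this entry. By 60.0 h its target of 0.654 M would have left 0.346 M of second substrate. Yet the first-order constant k, −ln(share of starting material left)/time, reads 0.00967 h⁻¹ at 15.0 h and 0.00981 h⁻¹ at 60.0 h. So I book no second substrate against target, as a judgement, since no reading measures it. Two entries remain, target and starting material left, and in red they add to 99.1%.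

Amber gives k = 0.0734 h⁻¹ at 8.00 h, and the two runs together, although they differ in second substrate as well as in temperature, give as my estimate an activation energy of 69.4 kJ mol⁻¹, which yields k(T). East then has x = 4.20, where the exposure x is the sum of k(T) times the time spent at T, and e^(−x) is the share left. South has 1.10, south-west 0.250, and west, adding its two stretches, 1.57. My target figures are 98.5%, 66.7%, 22.1% and 79.2%, so east leads. Amber's k over 20.0 h is lower, 0.0503 h⁻¹, so at large x my figures lean high.

The forecast gives 41% for east, 47% for south, 21% for south-west and 40% for west, with south leading, holding that the second substrate's use “caps target at 50% here”.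

The flasks give 89.7%, 60.6%, 24.2% and 69.9%, and east leads.

    starting material + free catalyst ⇌ catalyst intermediate A (K = 1.80 M⁻¹, k = 51.0 M⁻¹ h⁻¹, Ea = 62.0 kJ mol⁻¹, ΔH = −14.0 kJ mol⁻¹)
    catalyst intermediate A → free catalyst + target (k = 190 h⁻¹, Ea = 81.0 kJ mol⁻¹)
    second substrate + free catalyst ⇌ catalyst intermediate B (K = 0.470 M⁻¹, k = 200 M⁻¹ h⁻¹, Ea = 43.0 kJ mol⁻¹, ΔH = −29.0 kJ mol⁻¹)
    catalyst intermediate B → free catalyst + second product (k = 220 h⁻¹, Ea = 88.0 kJ mol⁻¹)
    crystals ⇌ target, rate k5*(cs5 - [target]) while solid is left; crystals form when [target] > cs5 (solubility = 1.20 M, k = 37.0 h⁻¹)
    free catalyst + target ⇌ idle complex (K = 8.10 M⁻¹, k = 0.250 M⁻¹ h⁻¹, Ea = 67.0 kJ mol⁻¹, ΔH = −61.0 kJ mol⁻¹)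
    (constants at 25 °C)

Target in east, 1.35 M, is more than the 0.750 M of second substrate charged, so the ledger stands without that entry. But my exposure ran high: the 10.3% of starting material left in east reads as x = 2.27, below my 4.20. In south-west the 75.7% of starting material left reads as x = 0.278, beside my 0.250. Part of what holds south-west at 24.2% is the time given, acting together with the turning of second substrate + free catalyst into catalyst intermediate B, both ways: at ten times the time south-west stands at 67.7%, and with that turning struck out at 29.3%.

For a flask like east kept at 15 °C, the exposure is 0.417, which gives 34.1% target. The computed flask gives 37.4%.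

All runs were computed for substances that don't exist.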